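The route rests on opening the dihydrofuran ring at C2–C3 and at O1–C7a, which leads back to a 2-fluorobenzaldehyde and an acylal of methacrolein. In the key step an iridium-catalysed, enantioselective anti-(benzoyloxy)allylation joins C2 to C3 and sets both stereocentres; carbonate base then shifts the benzoate from the C2 oxygen to the C3 oxygen, and the freed C2 alkoxide displaces fluoride at C7a to close the ring. The step exploits the anti 1,2-dioxygen pattern across C2–C3 of the dihydrofuran ring and the para relationship between the C5 acetyl group and C7a of the benzene ring, which makes C7a an SNAr site. Esterification with the (Z)-acid and MOM removal finish the synthesis.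

Key step: step 4

Remark: atom numbers are those of the 2,3-dihydro-1-benzofuran ring of the target (O1, C2, C3, C3a, C4 to C7, C7a).
Remark: the sense of induction of the ligand in step 4 is assumed; (R)-SEGPHOS is written for the (1S,2R) adduct, and (S)-SEGPHOS is used if the sense proves to be the opposite.

Step 1
Reactants: 1 1-(4-fluoro-2-hydroxyphenyl)ethan-1-one
Product: 2 5-acetyl-2-fluoro-4-hydroxybenzaldehyde
Conditions: hexamethylenetetramine, TFA, 85 °C; then 3 M HCl, 60 °C
Reagents that add atoms: hexamethylenetetramine C1N2CN3CN1CN(C2)C3; water O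
Why: Duff formylation, in which the iminium ion from hexamethylenetetramine attacks the position para to the phenol OH (the other activated position lies between OH and F and is more hindered) and acidic hydrolysis of the benzylic iminium gives the aldehyde.

Step 2
Reactants: 2 5-acetyl-2-fluoro-4-hydroxybenzaldehyde
Product: 3 5-acetyl-2-fluoro-4-(methoxymethoxy)benzaldehyde
Conditions: MOMCl, i-Pr2NEt, CH2Cl2, 0 °C → 23 °C
Reagents that add atoms: chloromethyl methyl ether COCCl
Why: O-alkylation of the acidic phenol (MOM ether formation) with a non-nucleophilic amine base, which should leave the doubly activated fluoride untouched and keeps the ring from becoming an electron-rich phenoxide in step 4.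

Step 3
Reactants: 4 methacrolein; 5 benzoic anhydride
Product: 6 2-methylprop-2-ene-1,1-diyl dibenzoate
Conditions: Sc(OTf)3 (cat.), BHT (cat.), CH2Cl2, 0 °C → 23 °C
Reagents that add atoms: none
Why: Lewis-acid-catalysed acylal (geminal diester) formation from an aldehyde and an anhydride, in which the acyloxocarbenium ion is trapped by benzoate at the former carbonyl carbon.

Step 4
Reactants: 3 5-acetyl-2-fluoro-4-(methoxymethoxy)benzaldehyde; 6 2-methylprop-2-ene-1,1-diyl dibenzoate
Product: 10 1-[(2R,3S)-3-hydroxy-6-(methoxymethoxy)-2-(prop-1-en-2-yl)-2,3-dihydro-1-benzofuran-5-yl]ethan-1-one, via anti hydroxy benzoate 7 (not isolated), via benzoyl-shifted hydroxy benzoate 8 (not isolated), via dihydrobenzofuranyl benzoate 9 (not isolated)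
Conditions: [Ir(cod)Cl]2 (2.5 mol%), (R)-SEGPHOS (5 mol%), 4-cyano-3-nitrobenzoic acid (10 mol%), K3PO4 (1 equiv), i-PrOH (2 equiv), THF, 60 °C; then Cs2CO3, DMF, 50 °C; then MeOH, 40 °C
Reagents that add atoms: none
Why: The cyclometallated iridium complex formed from [Ir(cod)Cl]2, (R)-SEGPHOS and 4-cyano-3-nitrobenzoic acid ionises acylal 6 to a 1-(benzoyloxy)-2-methylallyl iridium species, which adds through its oxygen-bearing carbon to aldehyde 3 in a closed chair transition state while i-PrOH serves as the terminal reductant (transfer-hydrogenative carbonyl anti-(α-acyloxy)allylation from an allylic gem-dicarboxylate, the closest known reaction type); this forms C2–C3. The (E)-σ-allyl geometry (benzoyloxy group trans to the iridium-bearing CH2) fixes the anti relationship of the two oxygens and the chiral ligand fixes the aldehyde face, so C3 (S) and C2 (R) are both set here in 7. Cs2CO3 in DMF then moves the benzoyl group from the C2 oxygen to the benzylic C3 oxygen through a five-membered orthoester anion (7 to 8), and the freed C2 alkoxide adds to C7a and expels fluoride (SNAr through a Meisenheimer anion stabilised by the para acetyl group at C5), which closes the dihydrofuran ring in a 5-exo mode and forms O1–C7a with retention at both stereocentres, so anti becomes trans (9). Only the C2 alkoxide can cyclise, because the C3 alkoxide would have to form a four-membered ring, so the acyl-shift equilibrium drains into 9, and methanol with the same base then cleaves the benzoate to give 10. The step needs aldehyde-over-ketone selectivity (the catalyst couples aldehydes but should leave the aryl methyl ketone alone), anti over syn addition, and intramolecular over intermolecular fluoride displacement; the MOM ether secures the last point by keeping the ring from becoming a deactivated phenoxide.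

Step 5
Reactants: 11 (2E)-but-2-enal
Product: 13 (2Z)-2-bromobut-2-enal, via 2,3-dibromobutanal 12 (not isolated)
Conditions: Br2, CH2Cl2, −10 °C; then Et3N, 0 °C → 23 °C
Reagents that add atoms: bromine BrBr
Why: Bromination–dehydrobromination, in which anti addition of bromine is followed by loss of HBr through the acidic α-hydrogen and should give the α-bromo enal with the methyl group still trans to the formyl group, the thermodynamically preferred (Z) isomer.

Step 6
Reactants: 13 (2Z)-2-bromobut-2-enal
Product: 14 (2Z)-2-bromobut-2-en-1-ol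
Conditions: NaBH4, CeCl3·7H2O, MeOH, 0 °C
Reagents that add atoms: none
Why: Luche reduction delivers hydride 1,2 to the aldehyde and should touch neither the vinyl bromide nor the double-bond geometry.

Step 7
Reactants: 14 (2Z)-2-bromobut-2-en-1-ol
Product: 16 (2Z)-2-(hydroxymethyl)but-2-enoic acid, via dilithiated vinyl alkoxide 15 (not isolated)
Conditions: t-BuLi (3.1 equiv), Et2O, −78 °C; then CO2, −78 °C → 0 °C; 1 M HCl work-up
Reagents that add atoms: carbon dioxide O=C=O
Why: Bromine–lithium exchange on the lithium alkoxide gives a vinyllithium that is configurationally stable at −78 °C, and its carboxylation proceeds with retention, which places the carboxyl group cis to the methyl group.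

Step 8
Reactants: 16 (2Z)-2-(hydroxymethyl)but-2-enoic acid
Product: 17 (2Z)-2-(acetoxymethyl)but-2-enoic acid
Conditions: Ac2O, pyridine, 0 °C → 23 °C; aqueous work-up
Reagents that add atoms: acetic anhydride CC(=O)OC(C)=O
Why: Acetylation of the primary allylic alcohol with acetic anhydride in pyridine; no nucleophilic catalyst is added so that the (Z)-enoate should not isomerise, and any mixed anhydride at the acid is hydrolysed on work-up.

Step 9
Reactants: 10 1-[(2R,3S)-3-hydroxy-6-(methoxymethoxy)-2-(prop-1-en-2-yl)-2,3-dihydro-1-benzofuran-5-yl]ethan-1-one; 17 (2Z)-2-(acetoxymethyl)but-2-enoic acid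
Product: 19 (2R,3S)-5-acetyl-6-(methoxymethoxy)-2-(prop-1-en-2-yl)-2,3-dihydro-1-benzofuran-3-yl (2Z)-2-(acetoxymethyl)but-2-enoate, via mixed trichlorobenzoic anhydride 18 (not isolated)
Conditions: 17, 2,4,6-trichlorobenzoyl chloride, Et3N, toluene, 23 °C; then 10, 75 °C
Reagents that add atoms: none
Why: Yamaguchi-type mixed-anhydride esterification run without DMAP, the variant suited to angelate-type (Z)-enoic acids because no nucleophilic catalyst is present that could add to the enoate and cause (Z) to (E) isomerisation or displace the allylic acetate; C3 is acylated at oxygen with retention.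

Step 10
Reactants: 19 (2R,3S)-5-acetyl-6-(methoxymethoxy)-2-(prop-1-en-2-yl)-2,3-dihydro-1-benzofuran-3-yl (2Z)-2-(acetoxymethyl)but-2-enoate
Product: 21 (2R,3S)-5-acetyl-6-hydroxy-2-(prop-1-en-2-yl)-2,3-dihydro-1-benzofuran-3-yl (2Z)-2-(acetoxymethyl)but-2-enoate, via aryl trimethylsilyl ether 20 (not isolated)
Conditions: TMSOTf, 2,2′-bipyridyl, CH2Cl2, 0 °C → 23 °C; then H2O
Reagents that add atoms: none
Why: Acetal cleavage of an aryl MOM ether by TMSOTf buffered with 2,2′-bipyridyl, which converts the ether into the aryl silyl ether under non-protic conditions; water then frees the hydrogen-bonded phenol, and the buffered medium should not ionise the benzylic ester.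

Compound list
1 | 1-(4-fluoro-2-hydroxyphenyl)ethan-1-one | CC(=O)c1ccc(F)cc1O | starting material
2 | 5-acetyl-2-fluoro-4-hydroxybenzaldehyde | CC(=O)c1cc(C=O)c(F)cc1O | intermediate
3 | 5-acetyl-2-fluoro-4-(methoxymethoxy)benzaldehyde | CC(=O)c1cc(C=O)c(F)cc1OCOC | intermediate
4 | methacrolein (2-methylprop-2-enal) | C=C(C)C=O | starting material
5 | benzoic anhydride | O=C(OC(=O)c1ccccc1)c1ccccc1 | starting material
6 | 2-methylprop-2-ene-1,1-diyl dibenzoate | C=C(C)C(OC(=O)c1ccccc1)OC(=O)c1ccccc1 | intermediate
7 | (1S,2R)-1-[5-acetyl-2-fluoro-4-(methoxymethoxy)phenyl]-1-hydroxy-3-methylbut-3-en-2-yl benzoate | C=C(C)[C@@H](OC(=O)c1ccccc1)[C@@H](O)c1cc(C(C)=O)c(OCOC)cc1F | intermediate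
8 | (1S,2R)-1-[5-acetyl-2-fluoro-4-(methoxymethoxy)phenyl]-2-hydroxy-3-methylbut-3-en-1-yl benzoate | C=C(C)[C@@H](O)[C@@H](OC(=O)c1ccccc1)c1cc(C(C)=O)c(OCOC)cc1F | intermediate
9 | (2R,3S)-5-acetyl-6-(methoxymethoxy)-2-(prop-1-en-2-yl)-2,3-dihydro-1-benzofuran-3-yl benzoate | C=C(C)[C@H]1Oc2cc(OCOC)c(C(C)=O)cc2[C@@H]1OC(=O)c1ccccc1 | intermediate
10 | 1-[(2R,3S)-3-hydroxy-6-(methoxymethoxy)-2-(prop-1-en-2-yl)-2,3-dihydro-1-benzofuran-5-yl]ethan-1-one | C=C(C)[C@H]1Oc2cc(OCOC)c(C(C)=O)cc2[C@@H]1O | intermediate
11 | (2E)-but-2-enal (crotonaldehyde) | C/C=C/C=O | starting material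
12 | (2R*,3S*)-2,3-dibromobutanal (racemic, one enantiomer drawn) | C[C@H](Br)[C@H](Br)C=O | intermediate
13 | (2Z)-2-bromobut-2-enal | C/C=C(\Br)C=O | intermediate
14 | (2Z)-2-bromobut-2-en-1-ol | C/C=C(\Br)CO | intermediate
15 | lithium (2E)-2-lithiobut-2-en-1-olate | C/C=C(\[Li])CO[Li] | intermediate
16 | (2Z)-2-(hydroxymethyl)but-2-enoic acid | C/C=C(\C(=O)O)CO | intermediate
17 | (2Z)-2-(acetoxymethyl)but-2-enoic acid | C/C=C(\C(=O)O)COC(C)=O | intermediate
18 | (2Z)-2-(acetoxymethyl)but-2-enoic 2,4,6-trichlorobenzoic anhydride | C/C=C(\C(=O)OC(=O)c1c(Cl)cc(Cl)cc1Cl)COC(C)=O | intermediate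
19 | (2R,3S)-5-acetyl-6-(methoxymethoxy)-2-(prop-1-en-2-yl)-2,3-dihydro-1-benzofuran-3-yl (2Z)-2-(acetoxymethyl)but-2-enoate | C=C(C)[C@H]1Oc2cc(OCOC)c(C(C)=O)cc2[C@@H]1OC(=O)/C(=C\C)COC(C)=O | intermediate
20 | (2R,3S)-5-acetyl-2-(prop-1-en-2-yl)-6-[(trimethylsilyl)oxy]-2,3-dihydro-1-benzofuran-3-yl (2Z)-2-(acetoxymethyl)but-2-enoate | C=C(C)[C@H]1Oc2cc(O[Si](C)(C)C)c(C(C)=O)cc2[C@@H]1OC(=O)/C(=C\C)COC(C)=O | intermediate
21 | (2R,3S)-5-acetyl-6-hydroxy-2-(prop-1-en-2-yl)-2,3-dihydro-1-benzofuran-3-yl (2Z)-2-(acetoxymethyl)but-2-enoate | C=C(C)[C@H]1Oc2cc(O)c(C(C)=O)cc2[C@@H]1OC(=O)/C(=C\C)COC(C)=O | target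

Total step count: 10.
Longest linear sequence: 6 steps (steps 5 to 10, from crotonaldehyde 11 to 21); the aryl branch takes 5 steps (steps 1, 2, 4, 9, 10).

Steps most likely to fail

Step 4. The 1,1-disubstituted alkene of acylal 6 may ionise slowly at iridium, the allyl species may leak through its (Z)-σ-allyl isomer so that anti selectivity erodes, and isopropoxide may displace the doubly activated fluoride of 3 before the C–C bond forms. The fallback sets out from 3, makes C2–C3 with a boron reagent and closes the ring in a separate operation. (Diisopropylamino)dimethyl(2-methylallyl)silane F1 (from 2-methylallylmagnesium chloride and chloro(diisopropylamino)dimethylsilane) is lithiated with n-BuLi/TMEDA and borylated with i-PrOBpin to the (E)-γ-silyl allylboronate F2. Chiral phosphoric acid-catalysed allylboration of 3 (TRIP antipode chosen for the (1S,2R) adduct, toluene, −30 °C) should give the anti β-hydroxysilane F3. Tamao–Fleming oxidation (H2O2, KF, KHCO3, THF/MeOH) replaces silicon by hydroxyl with retention and gives the anti diol F4. Cs2CO3 in DMF then closes the ring by SNAr, and the route is rejoined at 10.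

Step 9. The (Z)-enoate may isomerise to the (E)-isomer through reversible conjugate addition, the allylic acetate may be lost, and the benzylic alcohol may eliminate to the benzofuran on heating. The fallback sets out from 10 and 14 and builds the ester by carbonylation instead of acyl transfer. Bromo alcohol 14 is silylated (TBSCl, imidazole) to the vinyl bromide silyl ether F5. Alkoxycarbonylation of F5 with alcohol 10 (Pd(OAc)2, Xantphos, CO 1 atm, Et3N, toluene, 80 °C) should give, with retention of the alkene geometry, the silyloxymethyl ester F6. HF·pyridine frees the hydroxymethyl ester F7, and Ac2O/pyridine returns to the route at 19.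

Step 10. The electron-rich benzylic ester may ionise under the Lewis-acidic conditions and eliminate to the aromatic benzofuran, or the acetal cleavage may stall. The fallback sets out from 10 and changes the protecting group before the ester is present, so that the last step becomes a buffered fluoride desilylation. Alcohol 10 is treated with TMSOTf/2,2′-bipyridyl to give the bis(trimethylsilyl) ether F8, which aqueous work-up hydrolyses to the phenol diol F9. TBSCl/Et3N should silylate the more acidic phenol selectively to the aryl silyl ether F10. Esterification with 17 as in step 9 (through 18) gives the silyl-protected ester F11, and TBAF buffered with AcOH at 0 °C removes the aryl silyl group to reach 21.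

Further compounds
F1 | step 4 | N,N-diisopropyl-1,1-dimethyl-1-(2-methylprop-2-en-1-yl)silanamine | C=C(C)C[Si](C)(C)N(C(C)C)C(C)C
F2 | step 4 | N,N-diisopropyl-1,1-dimethyl-1-[(1E)-2-methyl-3-(4,4,5,5-tetramethyl-1,3,2-dioxaborolan-2-yl)prop-1-en-1-yl]silanamine | C/C(=C\[Si](C)(C)N(C(C)C)C(C)C)CB1OC(C)(C)C(C)(C)O1
F3 | step 4 | (1S,2R)-1-[5-acetyl-2-fluoro-4-(methoxymethoxy)phenyl]-2-[(diisopropylamino)dimethylsilyl]-3-methylbut-3-en-1-ol | C=C(C)[C@@H]([Si](C)(C)N(C(C)C)C(C)C)[C@@H](O)c1cc(C(C)=O)c(OCOC)cc1F
F4 | step 4 | (1S,2R)-1-[5-acetyl-2-fluoro-4-(methoxymethoxy)phenyl]-3-methylbut-3-ene-1,2-diol | C=C(C)[C@@H](O)[C@@H](O)c1cc(C(C)=O)c(OCOC)cc1F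
F5 | step 9 | {[(2Z)-2-bromobut-2-en-1-yl]oxy}(tert-butyl)dimethylsilane | C/C=C(\Br)CO[Si](C)(C)C(C)(C)C
F6 | step 9 | (2R,3S)-5-acetyl-6-(methoxymethoxy)-2-(prop-1-en-2-yl)-2,3-dihydro-1-benzofuran-3-yl (2Z)-2-{[(tert-butyldimethylsilyl)oxy]methyl}but-2-enoate | C=C(C)[C@H]1Oc2cc(OCOC)c(C(C)=O)cc2[C@@H]1OC(=O)/C(=C\C)CO[Si](C)(C)C(C)(C)C
F7 | step 9 | (2R,3S)-5-acetyl-6-(methoxymethoxy)-2-(prop-1-en-2-yl)-2,3-dihydro-1-benzofuran-3-yl (2Z)-2-(hydroxymethyl)but-2-enoate | C=C(C)[C@H]1Oc2cc(OCOC)c(C(C)=O)cc2[C@@H]1OC(=O)/C(=C\C)CO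
F8 | step 10 | 1-[(2R,3S)-2-(prop-1-en-2-yl)-3,6-bis[(trimethylsilyl)oxy]-2,3-dihydro-1-benzofuran-5-yl]ethan-1-one | C=C(C)[C@H]1Oc2cc(O[Si](C)(C)C)c(C(C)=O)cc2[C@@H]1O[Si](C)(C)C
F9 | step 10 | 1-[(2R,3S)-3,6-dihydroxy-2-(prop-1-en-2-yl)-2,3-dihydro-1-benzofuran-5-yl]ethan-1-one | C=C(C)[C@H]1Oc2cc(O)c(C(C)=O)cc2[C@@H]1O
F10 | step 10 | 1-[(2R,3S)-6-[(tert-butyldimethylsilyl)oxy]-3-hydroxy-2-(prop-1-en-2-yl)-2,3-dihydro-1-benzofuran-5-yl]ethan-1-one | C=C(C)[C@H]1Oc2cc(O[Si](C)(C)C(C)(C)C)c(C(C)=O)cc2[C@@H]1O
F11 | step 10 | (2R,3S)-5-acetyl-6-[(tert-butyldimethylsilyl)oxy]-2-(prop-1-en-2-yl)-2,3-dihydro-1-benzofuran-3-yl (2Z)-2-(acetoxymethyl)but-2-enoate | C=C(C)[C@H]1Oc2cc(O[Si](C)(C)C(C)(C)C)c(C(C)=O)cc2[C@@H]1OC(=O)/C(=C\C)COC(C)=O
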